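**Retrosynthetic overview**
- Feature: in ring A (the formyl phenol arene) the C-OH carbon and the only C-H carbon are neighbours, flanked by C-CHO and C-CH3. The other two adjacent carbons (C-O ether, C-C(=O)O) are shared with the seven-membered lactone ring C. Ring A therefore splits into an HC≡C-OEt unit and the C3-C6 diene of a 2-pyranone already fused to ring C.
- Last events: inverse-demand Diels-Alder addition of ethoxyacetylene across pyranone C3/C6 with loss of CO2 builds ring A, then the O-ethyl group is cleaved.
- Ring C: the ring B C6 phenol displaces a chloride at pyranone C4, then the pyranone C5 acid lactonises onto the ring B C7 phenol.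
- Pyranone: benzyl acetoacetate plus malonyl dichloride, then chloroformylation. Rings B/D: 2,4-dihydroxy-6-methylacetophenone by O-benzylation, para-hydroxylation and chromanone annulation with acetone.
- Ring order: ring D (the chromanone heterocycle on ring B) and the 2-pyranone in parallel, then ring C, then ring A.

Key step: step 9

Remark: the target has no stereocentre. Locants are those of chroman-4-one (O1, C2 gem-dimethyl, C4 ketone, C5 methyl, C6, C7) and of pyran-2-one (O1, C2 carbonyl, C3 to C6).

Step 1
Reactants: 1 2,4-dihydroxy-6-methylacetophenone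
Product: 2 4-(benzyloxy)-2-hydroxy-6-methylacetophenone
Conditions: BnBr (1.05 equiv), K2CO3, MeCN, 60 °C
Reagents that add atoms: benzyl bromide, BrCc1ccccc1
Why: Williamson ether synthesis: the C2 hydroxyl is held in a hydrogen bond to the acetyl oxygen, so only the C4 hydroxyl (the future C7 oxygen of ring B) is ionised and alkylated.

Step 2
Reactants: 2 4-(benzyloxy)-2-hydroxy-6-methylacetophenone
Product: 4 4-(benzyloxy)-2,5-dihydroxy-6-methylacetophenone, via potassium aryl sulfate 3 (not isolated)
Conditions: K2S2O8, aq KOH, pyridine, 0 °C to rt; then aq HCl, 85 °C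
Reagents that add atoms: potassium persulfate, [K+].[K+].[O-]S(=O)(=O)OOS(=O)(=O)[O-]
Why: Elbs persulfate oxidation: the phenoxide of 2 attacks the peroxide oxygen through the carbon para to its own oxygen (C5, the only open para site) to give sulfate 3, whose S-O bond hot dilute acid hydrolyses without touching the benzyl ether or the ketone.

Step 3
Reactants: 4 4-(benzyloxy)-2,5-dihydroxy-6-methylacetophenone; 5 acetone
Product: 7 7-(benzyloxy)-6-hydroxy-2,2,5-trimethylchroman-4-one, via dimethyl enone 6 (not isolated)
Conditions: pyrrolidine (0.5 equiv), excess acetone, EtOH, argon, 60 °C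
Reagents that add atoms: none
Why: Kabbe chromanone synthesis: pyrrolidine mediates aldol condensation of the acetyl methyl group with acetone to enone 6 and the ortho phenol closes ring D by 6-endo-trig oxa-Michael addition, while the other phenol, meta to the acyl group, cannot reach the enone and remains as the free C6 hydroxyl.

Step 4
Reactants: 8 benzyl acetoacetate; 9 malonyl dichloride
Product: 11 benzyl 4-hydroxy-6-methyl-2-oxo-2H-pyran-5-carboxylate, via C-acylated acid chloride 10 (not isolated)
Conditions: 1,2-dichloroethane, 50 °C, N2 sweep, 1.0 equiv of 9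
Reagents that add atoms: none
Why: Known 4-hydroxy-2-pyranone synthesis from 1,3-dicarbonyl compounds and malonyl dichloride: C-acylation at the active methylene gives 10 and the acetyl enol oxygen closes on the second acid chloride, the benzyl ester being chosen because it withstands the HCl evolved where a tert-butyl ester would not.

Step 5
Reactants: 11 benzyl 4-hydroxy-6-methyl-2-oxo-2H-pyran-5-carboxylate
Product: 13 benzyl 4-chloro-3-formyl-6-methyl-2-oxo-2H-pyran-5-carboxylate, via iminium chloride 12 (not isolated)
Conditions: POCl3 (2.5 equiv), DMF, 0 to 50 °C; then ice-water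
Reagents that add atoms: N,N-dimethylformamide, CN(C)C=O; phosphoryl chloride, O=P(Cl)(Cl)Cl; water, O
Why: Vilsmeier-Haack-Arnold chloroformylation, established for 4-hydroxycoumarins and 4-hydroxy-6-methyl-2-pyranone: enolic C3 attacks the chloromethyleneiminium ion, the activated C4 oxygen is exchanged for chloride and water hydrolyses 12, with limited reagent and temperature keeping the acidic C6 methyl group from reacting.

Step 6
Reactants: 7 7-(benzyloxy)-6-hydroxy-2,2,5-trimethylchroman-4-one; 13 benzyl 4-chloro-3-formyl-6-methyl-2-oxo-2H-pyran-5-carboxylate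
Product: 14 benzyl 4-{[7-(benzyloxy)-2,2,5-trimethyl-4-oxochroman-6-yl]oxy}-3-formyl-6-methyl-2-oxo-2H-pyran-5-carboxylate
Conditions: K2CO3, MeCN, 0 °C to rt
Reagents that add atoms: none
Why: Addition-elimination (vinylogous acyl substitution) as known for 4-chloro-3-formylcoumarins with phenols: C4 is a vinylogous acid chloride activated by the formyl, lactone and ester carbonyls, and since the C6 hydroxyl is the only free phenol of 7 the ether regiochemistry is fixed.

Step 7
Reactants: 14 benzyl 4-{[7-(benzyloxy)-2,2,5-trimethyl-4-oxochroman-6-yl]oxy}-3-formyl-6-methyl-2-oxo-2H-pyran-5-carboxylate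
Product: 15 3-formyl-4-[(7-hydroxy-2,2,5-trimethyl-4-oxochroman-6-yl)oxy]-6-methyl-2-oxo-2H-pyran-5-carboxylic acid
Conditions: H2 (1 atm), 10% Pd/C, EtOAc, rt, stopped after uptake of two equivalents
Reagents that add atoms: none
Why: Catalytic hydrogenolysis of a benzyl ester and an aryl benzyl ether, which should outrun reduction of the tetrasubstituted pyranone C=C bonds and of the donor-conjugated aldehyde, as in benzyl-protected formyl depsides, and which avoids the nucleophiles that would displace the C4 aryloxy group.

Step 8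
Reactants: 15 3-formyl-4-[(7-hydroxy-2,2,5-trimethyl-4-oxochroman-6-yl)oxy]-6-methyl-2-oxo-2H-pyran-5-carboxylic acid
Product: 17 fused pyranone (3-formyl-6-methyl-2-pyranone whose C4 is bound to the ring B C6 oxygen and whose C5 carbonyl is esterified by the ring B C7 oxygen; the pyranone analogue of the depsidone), via O-acylisourea 16 (not isolated)
Conditions: DCC, CH2Cl2 (high dilution), 0 °C to rt
Reagents that add atoms: none
Why: Carbodiimide lactonisation as used to close 2-(2-hydroxyaryloxy)benzoic acids to depsidones: the C7 phenol attacks 16 in a 7-exo-trig closure of ring C, and the absence of base and nucleophilic catalyst keeps the phenol protonated, so no Smiles migration of the pyranone from O6 to O7 and no displacement at C4 is expected.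

Step 9
Reactants: 17 fused pyranone; 18 ethoxyacetylene
Product: 20 O-ethyl mollicellin A, via bridged lactone 19 (not isolated)
Conditions: ethoxyacetylene (5 equiv, solution in hexanes), toluene, sealed tube, base-washed glass, 80 °C
Reagents that add atoms: none
Why: The 3-formyl group, the C2 lactone carbonyl and the C5 acyl group make the C3=C4-C5=C6 diene of 17 strongly electron-poor, so the electron-rich alkyne adds in an asynchronous inverse-electron-demand Diels-Alder reaction, its nucleophilic CH carbon bonding to C6 (beta to the C5 carbonyl, delta to the formyl and C2 carbonyls) and its ethoxy-bearing carbon bonding to C3. The 2-oxabicyclo[2.2.2]octadienone 19 then expels CO2 in an irreversible retro-Diels-Alder reaction and delivers ring A already aromatic, without an oxidant. The closest known reaction type is the cycloaddition of 3-acyl- and 5-alkoxycarbonyl-2-pyranones with ynamines, alkoxyalkynes and ketene acetals followed by CO2 extrusion, which places the donor ortho to the 3-acyl group. Ring A closes by intermolecular (4+2) cycloaddition that forms the C6-CH and C3-C(OEt) bonds, with rings B, C and D as spectators. The two bridgehead stereocentres of 19 form as a racemate, are fixed relative to each other by the bicycle and vanish on aromatisation, so no stereocontrol is needed. The step needs regioselectivity (CH to C6) and periselectivity (the carbodiene, not the O=CH-C3=C4 oxadiene or the formyl C=O): C6 carries the largest LUMO coefficient, C4 is a donor-bearing, fully substituted carbon locked in ring C, and acid-free conditions suppress (2+2) addition to the aldehyde.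

Step 10
Reactants: 20 O-ethyl mollicellin A
Product: 22 mollicellin A, via dichloroboron aryloxide 21 (not isolated)
Conditions: BCl3 (3 equiv), CH2Cl2, -78 to 0 °C; then H2O
Reagents that add atoms: none
Why: Chelation-directed ether cleavage: BCl3 bridges the formyl oxygen and the ortho ethoxy oxygen and chloride removes the ethyl group by SN2, whereas the diaryl ether cannot undergo SN2, and the aryl lactone and the ring D ether lack such a chelate, so hydrolysis of 21 should give the hydrogen-bonded salicylaldehyde.

**Compound list**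
1 | 2,4-dihydroxy-6-methylacetophenone | CC(=O)c1c(C)cc(O)cc1O | starting material
2 | 4-(benzyloxy)-2-hydroxy-6-methylacetophenone | CC(=O)c1c(C)cc(OCc2ccccc2)cc1O | intermediate
3 | potassium 3-acetyl-6-(benzyloxy)-4-hydroxy-2-methylphenyl sulfate | CC(=O)c1c(C)c(OS(=O)(=O)[O-])c(OCc2ccccc2)cc1O.[K+] | intermediate
4 | 4-(benzyloxy)-2,5-dihydroxy-6-methylacetophenone | CC(=O)c1c(C)c(O)c(OCc2ccccc2)cc1O | intermediate
5 | acetone | CC(C)=O | starting material
6 | 1-[4-(benzyloxy)-3,6-dihydroxy-2-methylphenyl]-3-methylbut-2-en-1-one | CC(C)=CC(=O)c1c(C)c(O)c(OCc2ccccc2)cc1O | intermediate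
7 | 7-(benzyloxy)-6-hydroxy-2,2,5-trimethylchroman-4-one | CC1(C)CC(=O)c2c(C)c(O)c(OCc3ccccc3)cc2O1 | intermediate
8 | benzyl acetoacetate | CC(=O)CC(=O)OCc1ccccc1 | starting material
9 | malonyl dichloride | O=C(Cl)CC(=O)Cl | starting material
10 | benzyl 2-acetyl-5-chloro-3,5-dioxopentanoate | CC(=O)C(C(=O)OCc1ccccc1)C(=O)CC(=O)Cl | intermediate
11 | benzyl 4-hydroxy-6-methyl-2-oxo-2H-pyran-5-carboxylate | CC1=C(C(=O)OCc2ccccc2)C(O)=CC(=O)O1 | intermediate
12 | {5-[(benzyloxy)carbonyl]-4-chloro-6-methyl-2-oxo-2H-pyran-3-yl}methylidene(dimethyl)ammonium chloride | CC1=C(C(=O)OCc2ccccc2)C(Cl)=C(C=[N+](C)C)C(=O)O1.[Cl-] | intermediate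
13 | benzyl 4-chloro-3-formyl-6-methyl-2-oxo-2H-pyran-5-carboxylate | CC1=C(C(=O)OCc2ccccc2)C(Cl)=C(C=O)C(=O)O1 | intermediate
14 | benzyl 4-{[7-(benzyloxy)-2,2,5-trimethyl-4-oxochroman-6-yl]oxy}-3-formyl-6-methyl-2-oxo-2H-pyran-5-carboxylate | CC1=C(C(=O)OCc2ccccc2)C(Oc2c(C)c3C(=O)CC(C)(C)Oc3cc2OCc2ccccc2)=C(C=O)C(=O)O1 | intermediate
15 | 3-formyl-4-[(7-hydroxy-2,2,5-trimethyl-4-oxochroman-6-yl)oxy]-6-methyl-2-oxo-2H-pyran-5-carboxylic acid | CC1=C(C(=O)O)C(Oc2c(C)c3C(=O)CC(C)(C)Oc3cc2O)=C(C=O)C(=O)O1 | intermediate
16 | O-acylisourea from acid 15 and DCC | CC1=C(C(=O)OC(=NC2CCCCC2)NC2CCCCC2)C(Oc2c(C)c3C(=O)CC(C)(C)Oc3cc2O)=C(C=O)C(=O)O1 | intermediate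
17 | fused pyranone, the 3-formyl-6-methyl-2-pyranone analogue of the depsidone (C4-O-C6 of ring B, C5-C(=O)-O-C7 of ring B) | CC1=C2C(=O)Oc3cc4OC(C)(C)CC(=O)c4c(C)c3OC2=C(C=O)C(=O)O1 | intermediate
18 | ethoxyacetylene | C#COCC | starting material
19 | bridged 2-oxabicyclo[2.2.2]octa-5,7-dien-3-one adduct (racemic, one enantiomer drawn; methyl and formyl on the bridgeheads) | C[C@@]12OC(=O)[C@@](C=O)(C(OCC)=C1)C1=C2C(=O)Oc2cc3OC(C)(C)CC(=O)c3c(C)c2O1 | intermediate
20 | O-ethyl mollicellin A | CCOc1cc(C)c2C(=O)Oc3cc4OC(C)(C)CC(=O)c4c(C)c3Oc2c1C=O | intermediate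
21 | dichloroboron aryloxide of mollicellin A | Cc1cc(OB(Cl)Cl)c(C=O)c2c1C(=O)Oc1cc3c(c(C)c1O2)C(=O)CC(C)(C)O3 | intermediate
22 | mollicellin A | Cc1cc(O)c(C=O)c2c1C(=O)Oc1cc3c(c(C)c1O2)C(=O)CC(C)(C)O3 | target

**Totals**
- Total step count: 10.
- Longest linear sequence: 8 steps (steps 1, 2, 3, 6, 7, 8, 9, 10).

**Steps most likely to fail**

1. Step 9.
   - Risk: bond formation at two fully substituted diene termini may be slower than the thermal retro-ene decay of ethoxyacetylene. The ynol ether may also add to the formyl C=O or to the oxadiene instead of the carbodiene.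
   - Fallback: setting out from 17, the alkyne is replaced by 1,1-diethoxyethene (ketene diethyl acetal, C=C(OCC)OCC; toluene, rt to 80 °C). This is a more nucleophilic and thermally robust two-carbon partner at the alkene oxidation level.
   - Its CH2 carbon should bond to C6 and its acetal carbon to C3, giving the bridged gem-diethoxy lactone F1, which loses CO2 to the gem-diethoxy cyclohexadiene F2.
   - Loss of ethanol from F2 (on heating or with catalytic pyridinium tosylate) aromatises ring A. The route is rejoined at 20.

2. Step 2.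
   - Risk: attack of persulfate at a para carbon flanked by methyl and benzyloxy may be slow, so oxidative degradation of the phenoxide and recovery of unchanged phenol could dominate. The benzyl ether may also erode during the hot acid hydrolysis.
   - Fallback: setting out from 2, the oxygen is brought in through a halide and a boronate. NBS (MeCN, 0 °C) should brominate para to the free phenol to give 4-(benzyloxy)-5-bromo-2-hydroxy-6-methylacetophenone F3.
   - Kabbe annulation of F3 with acetone 5 and pyrrolidine gives 7-(benzyloxy)-6-bromo-2,2,5-trimethylchroman-4-one F4.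
   - Miyaura borylation (B2pin2, PdCl2(dppf), KOAc, dioxane, 90 °C) gives the C6 pinacol boronate F5.
   - Oxidation of F5 (H2O2, aq NaOH, THF, 0 °C) rejoins the route at 7.

3. Step 7.
   - Risk: the formyl group may be over-reduced, or the electron-poor pyranone C=C bonds saturated, before the hindered aryl benzyl ether has been cleaved.
   - Fallback: setting out from 14, the order of ring formation is inverted. Heating 14 with ethoxyacetylene 18 as in step 9 lets cycloaddition and CO2 loss build ring A first, giving benzyl 2-{[7-(benzyloxy)-2,2,5-trimethyl-4-oxochroman-6-yl]oxy}-4-ethoxy-3-formyl-6-methylbenzoate F6.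
   - Hydrogenolysis (H2, Pd/C, EtOAc) then meets only an aromatic aldehyde flanked by two oxygens, and should give 4-ethoxy-3-formyl-2-[(7-hydroxy-2,2,5-trimethyl-4-oxochroman-6-yl)oxy]-6-methylbenzoic acid F7.
   - DCC closes F7 in the classical depsidone lactonisation. The route is rejoined at 20.

**Further compounds**
F1 | step 9 | bridged gem-diethoxy lactone (racemic, one enantiomer drawn) | CCOC1(OCC)C[C@@]2(C)OC(=O)[C@]1(C=O)C1=C2C(=O)Oc2cc3OC(C)(C)CC(=O)c3c(C)c2O1
F2 | step 9 | gem-diethoxy cyclohexadiene (dihydro ring A with C(OEt)2 next to the formyl carbon and CH2 next to the methyl carbon) | CCOC1(OCC)CC(C)=C2C(=O)Oc3cc4OC(C)(C)CC(=O)c4c(C)c3OC2=C1C=O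
F3 | step 2 | 4-(benzyloxy)-5-bromo-2-hydroxy-6-methylacetophenone | CC(=O)c1c(C)c(Br)c(OCc2ccccc2)cc1O
F4 | step 2 | 7-(benzyloxy)-6-bromo-2,2,5-trimethylchroman-4-one | CC1(C)CC(=O)c2c(C)c(Br)c(OCc3ccccc3)cc2O1
F5 | step 2 | 7-(benzyloxy)-2,2,5-trimethyl-6-(4,4,5,5-tetramethyl-1,3,2-dioxaborolan-2-yl)chroman-4-one | CC1(C)CC(=O)c2c(C)c(B3OC(C)(C)C(C)(C)O3)c(OCc3ccccc3)cc2O1
F6 | step 7 | benzyl 2-{[7-(benzyloxy)-2,2,5-trimethyl-4-oxochroman-6-yl]oxy}-4-ethoxy-3-formyl-6-methylbenzoate | CCOc1cc(C)c(C(=O)OCc2ccccc2)c(Oc2c(C)c3C(=O)CC(C)(C)Oc3cc2OCc2ccccc2)c1C=O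
F7 | step 7 | 4-ethoxy-3-formyl-2-[(7-hydroxy-2,2,5-trimethyl-4-oxochroman-6-yl)oxy]-6-methylbenzoic acid | CCOc1cc(C)c(C(=O)O)c(Oc2c(C)c3C(=O)CC(C)(C)Oc3cc2O)c1C=O
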